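**Strategy.** Ring A is disconnected at C1–C10 and C2–C3 (labdane numbering). The key step exploits that C1 and C2 of ring A are bare methylenes lying between the quaternary C10 and the C3 next to quaternary C4. A traceless two-carbon linchpin, vinyltriphenylphosphonium bromide, is stitched between the C10 enolate of a ring B ketone and a C3 aldehyde by Michael addition and intramolecular Wittig olefination. This closes ring A and sets the C10 quaternary centre in one operation. The precursor is a monocyclic keto aldehyde whose C4 and C5 centres come from a Claisen chirality transfer and a lactone alkylation. (S)-Citronellol supplies C11 to C16; hydroboration sets C8 and C9.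

Key step: step 8

Remark: positions are given in labdane numbering (ring A = C1–C5, C10; ring B = C5–C10; C18 = the acyloxymethyl carbon on C4; side chain C11–C16). The target is read from its SMILES as the (4S,5S,8S,9S,10R,13S) isomer carrying a (Z)-2-methylbut-2-enoate (angelate).
Remark: where an intermediate is an inconsequential epimer mixture at a centre that is planarised later, that centre is left undefined in its SMILES.

Step 1
Reactants: 1 2-methylcyclohex-2-en-1-one
Product: 2 (1R)-2-methylcyclohex-2-en-1-ol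
Conditions: (S)-2-methyl-CBS-oxazaborolidine (cat.), BH3·SMe2, THF, −20 °C
Reagents that add atoms: none
Why: CBS reduction, in which the catalyst–borane complex binds the ketone with the methyl-bearing vinyl arm as the large group and should deliver hydride to the face that gives the R carbinol by the standard model.

Step 2
Reactants: 2 (1R)-2-methylcyclohex-2-en-1-ol; 3 triethyl orthopropionate
Product: 5 ethyl 2-[(1R)-2-methylcyclohex-2-en-1-yl]propanoate (both epimers at the α-carbon), via mixed ketene acetal 4 (not isolated)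
Conditions: EtCO2H (cat.), 140 °C, EtOH distilled off
Reagents that add atoms: none
Why: Johnson–Claisen rearrangement, whose suprafacial [3,3] shift across the ring transfers the C9–O stereocentre of 2 to C5 and moves the double bond to C9=C10 (the C4 epimer mixture is erased in step 4).

Step 3
Reactants: 5 ethyl 2-[(1R)-2-methylcyclohex-2-en-1-yl]propanoate
Product: 7 (3aR,7S,7aS)-7-iodo-3,7a-dimethylhexahydro-1-benzofuran-2(3H)-one (both C3 epimers), via lithium carboxylate 6 (not isolated)
Conditions: LiOH, THF/MeOH/H2O, 50 °C; then NaHCO3, I2, KI, H2O/THF, 0 to 25 °C, dark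
Reagents that add atoms: lithium hydroxide [Li+].[OH-]; iodine II
Why: saponification followed by iodolactonisation, in which the carboxylate tethered at C5 opens the iodonium ion at the tertiary C10 in a 5-exo mode and so fixes a cis-fused γ-lactone with iodine anti at C9.

Step 4
Reactants: 7 (3aR,7S,7aS)-7-iodo-3,7a-dimethylhexahydro-1-benzofuran-2(3H)-one
Product: 8 (3S,3aR,7S,7aS)-3-[(benzyloxy)methyl]-7-iodo-3,7a-dimethylhexahydro-1-benzofuran-2(3H)-one
Conditions: LiN(iPr)2, THF, −78 °C; BnOCH2Cl, DMPU, −78 to −40 °C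
Reagents that add atoms: benzyl chloromethyl ether ClCOCc1ccccc1
Why: lactone enolate alkylation, in which the electrophile should enter the convex face of the cis-fused bicycle anti to the cyclohexane bond at C5, placing the benzyloxymethyl group cis to H5 and thereby setting the quaternary C4.

Step 5
Reactants: 8 (3S,3aR,7S,7aS)-3-[(benzyloxy)methyl]-7-iodo-3,7a-dimethylhexahydro-1-benzofuran-2(3H)-one
Product: 9 (2S)-3-(benzyloxy)-2-methyl-2-[(1S)-2-methylcyclohex-2-en-1-yl]propanoic acid
Conditions: Zn dust, AcOH/THF, 25 °C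
Reagents that add atoms: none
Why: reductive β-elimination of the iodo lactone (zinc insertion into the C–I bond and expulsion of the carboxylate) should return the C9=C10 alkene without touching C4 or C5.

Step 6
Reactants: 9 (2S)-3-(benzyloxy)-2-methyl-2-[(1S)-2-methylcyclohex-2-en-1-yl]propanoic acid
Product: 10 (2R)-3-(benzyloxy)-2-[(1S,2S,3S)-3-hydroxy-2-methylcyclohexyl]-2-methylpropan-1-ol
Conditions: BH3·THF (excess), THF, 0 to 25 °C; then NaOH, H2O2, 0 °C
Reagents that add atoms: hydrogen peroxide OO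
Why: borane reduces the acid to the primary alcohol and hydroborates the trisubstituted alkene with boron at C9, syn and anti to the C5 substituent, and oxidation with retention gives the secondary alcohol (C9 and C10 are planarised later).

Step 7
Reactants: 10 (2R)-3-(benzyloxy)-2-[(1S,2S,3S)-3-hydroxy-2-methylcyclohexyl]-2-methylpropan-1-ol
Product: 11 (2S)-3-(benzyloxy)-2-methyl-2-[(1S)-2-methyl-3-oxocyclohexyl]propanal (epimers at the methyl-bearing ring carbon)
Conditions: (COCl)2, DMSO, CH2Cl2, −78 °C; Et3N, −78 to 0 °C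
Reagents that add atoms: none
Why: Swern oxidation of both alcohols, giving an aldehyde that has no α-hydrogen and therefore cannot epimerise at C4 or eliminate the β-alkoxy group.

Step 8
Reactants: 11 (2S)-3-(benzyloxy)-2-methyl-2-[(1S)-2-methyl-3-oxocyclohexyl]propanal; 12 vinyltriphenylphosphonium bromide
Product: 15 (4aR,5S,8aR)-5-[(benzyloxy)methyl]-5,8a-dimethyl-3,4,4a,5,8,8a-hexahydronaphthalen-1(2H)-one, via sodium enolate 13 (not isolated), via phosphonium ylide 14 (not isolated)
Conditions: NaH (1.0 equiv), THF, 0 to 25 °C; then 12, THF/DMF, 25 to 50 °C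
Reagents that add atoms: none
Why: The more substituted C9=C10 sodium enolate 13, formed under equilibrating conditions, adds through C10 to the β-carbon of the vinylphosphonium salt (C1–C10 bond) to give the non-stabilised ylide 14, whose carbanionic C2 attacks the C3 aldehyde and collapses through an oxaphosphetane to the C2=C3 alkene and Ph3P=O. The closest known reaction type is the Michael addition–intramolecular Wittig annulation of enolates with vinylphosphonium salts, which also serves as the ring-closing stage of Michael–Michael–ring-closure sequences on 2-methylcycloalkenone enolates. Ring A is closed by a 6-exo-trig attack of the ylide carbon on the exocyclic C=O, and the six-membered ring can only hold the Z alkene. The new quaternary stereocentre C10 is set in the Michael step, where the acceptor should approach the enolate face anti to the bulky quaternary substituent on C5, placing C1 trans to C4 and the C10 methyl trans to H5 (trans ring fusion). The step needs regioselection for C10 over C8, which rests on thermodynamic enolate formation and on the fact that only the C10 adduct can reach the aldehyde through a six-membered transition state, while the C8 enolate can only enter a reversible aldol. The aldehyde cannot enolise because C4 is quaternary, so it waits intact for the ylide.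

Step 9
Reactants: 15 (4aR,5S,8aR)-5-[(benzyloxy)methyl]-5,8a-dimethyl-3,4,4a,5,8,8a-hexahydronaphthalen-1(2H)-one
Product: 16 (4aR,5S,8aR)-5-[(benzyloxy)methyl]-2,5,8a-trimethyl-3,4,4a,5,8,8a-hexahydronaphthalen-1(2H)-one (both C2 epimers)
Conditions: LiN(iPr)2, THF, −78 °C; MeI, −78 to −20 °C
Reagents that add atoms: iodomethane CI
Why: enolate methylation that is regiospecific because C8 is the only enolisable position of the C9 ketone (C10 is quaternary), installing C17 at a centre that is planarised in step 10.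

Step 10
Reactants: 16 (4aR,5S,8aR)-5-[(benzyloxy)methyl]-2,5,8a-trimethyl-3,4,4a,5,8,8a-hexahydronaphthalen-1(2H)-one
Product: 17 (4aR,5S,8aR)-5-[(benzyloxy)methyl]-2,5,8a-trimethyl-3,4,4a,5,8,8a-hexahydronaphthalen-1-yl trifluoromethanesulfonate
Conditions: KN(SiMe3)2, THF, −78 °C; PhNTf2, −78 to 0 °C
Reagents that add atoms: N-phenylbis(trifluoromethanesulfonimide) FC(F)(F)S(=O)(=O)N(c1ccccc1)S(=O)(=O)C(F)(F)F
Why: O-sulfonylation of the only possible enolate should give the tetrasubstituted C8=C9 enol triflate as the handle for attaching the side chain.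

Step 11
Reactants: 18 (3S)-3,7-dimethyloct-6-en-1-ol ((S)-citronellol)
Product: 19 tert-butyl{[(3S)-3,7-dimethyloct-6-en-1-yl]oxy}dimethylsilane
Conditions: TBSCl, imidazole, DMF, 25 °C
Reagents that add atoms: tert-butyldimethylsilyl chloride CC(C)(C)[Si](C)(C)Cl
Why: standard silylation of the primary alcohol, which masks the future C15 oxygen until the last two steps.

Step 12
Reactants: 19 tert-butyl{[(3S)-3,7-dimethyloct-6-en-1-yl]oxy}dimethylsilane
Product: 20 (4S)-6-[(tert-butyldimethylsilyl)oxy]-4-methylhexanal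
Conditions: O3, CH2Cl2/MeOH, −78 °C; then Me2S, −78 to 25 °C
Reagents that add atoms: ozone [O-][O+]=O
Why: ozonolysis with reductive work-up cleaves the trisubstituted alkene to the aldehyde without touching the remote stereocentre.

Step 13
Reactants: 20 (4S)-6-[(tert-butyldimethylsilyl)oxy]-4-methylhexanal
Product: 21 tert-butyldimethyl{[(3R)-3-methylpent-4-en-1-yl]oxy}silane
Conditions: [Rh(cod)OMe]2 (cat.), Xantphos (cat.), 3-methoxybenzoic acid (cat.), norbornadiene, THF, 60 °C
Reagents that add atoms: none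
Why: rhodium-catalysed transfer hydroformylation (dehydroformylation), in which the acyl rhodium hydride loses CO, β-hydride elimination gives the terminal alkene one carbon shorter, and the formyl unit is passed to the strained acceptor, leaving the methyl-bearing stereocentre untouched.

Step 14
Reactants: 17 (4aR,5S,8aR)-5-[(benzyloxy)methyl]-2,5,8a-trimethyl-3,4,4a,5,8,8a-hexahydronaphthalen-1-yl trifluoromethanesulfonate; 21 tert-butyldimethyl{[(3R)-3-methylpent-4-en-1-yl]oxy}silane
Product: 23 tert-butyl({(3S)-5-[(4aS,5S,8aR)-5-[(benzyloxy)methyl]-2,5,8a-trimethyl-3,4,4a,5,8,8a-hexahydronaphthalen-1-yl]-3-methylpentyl}oxy)dimethylsilane, via B-alkyl-9-BBN borane 22 (not isolated)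
Conditions: 21, 9-BBN, THF, 25 °C; then 17, Pd(dppf)Cl2, AsPh3, Cs2CO3, DMF/H2O, 25 to 50 °C
Reagents that add atoms: none
Why: anti-Markovnikov hydroboration of the vinyl group followed by B-alkyl Suzuki–Miyaura coupling with the enol triflate should form the C9–C11 bond and deliver the side chain with its C13 centre from citronellol.

Step 15
Reactants: 23 tert-butyl({(3S)-5-[(4aS,5S,8aR)-5-[(benzyloxy)methyl]-2,5,8a-trimethyl-3,4,4a,5,8,8a-hexahydronaphthalen-1-yl]-3-methylpentyl}oxy)dimethylsilane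
Product: 24 [(1S,4aR,8aS)-5-{(3S)-5-[(tert-butyldimethylsilyl)oxy]-3-methylpentyl}-1,4a,6-trimethyl-1,2,3,4,4a,7,8,8a-octahydronaphthalen-1-yl]methanol
Conditions: H2 (1 atm), Pd/C, EtOAc, 25 °C
Reagents that add atoms: none
Why: heterogeneous hydrogenation should saturate the cis-disubstituted C2=C3 alkene and cleave the benzyl ether, while the tetrasubstituted C8=C9 alkene next to the quaternary C10 stays inert.

Step 16
Reactants: 24 [(1S,4aR,8aS)-5-{(3S)-5-[(tert-butyldimethylsilyl)oxy]-3-methylpentyl}-1,4a,6-trimethyl-1,2,3,4,4a,7,8,8a-octahydronaphthalen-1-yl]methanol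
Product: 25 (1S,2S,4aS,5S,8aR)-1-{(3S)-5-[(tert-butyldimethylsilyl)oxy]-3-methylpentyl}-5-(hydroxymethyl)-2,5,8a-trimethyldecahydronaphthalen-2-ol
Conditions: BH3·THF (excess), THF, 0 to 25 °C; then NaOH, H2O2, 0 to 25 °C
Reagents that add atoms: hydrogen peroxide OO
Why: hydroboration–oxidation of the tetrasubstituted alkene, in which syn addition of H–B from the face opposite the axial C10 methyl with boron at the less hindered C8 (C9 is neopentyl) should set 9-H and the equatorial 8-OH with the axial 8-methyl together, the oxidation proceeding with retention.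

Step 17
Reactants: 25 (1S,2S,4aS,5S,8aR)-1-{(3S)-5-[(tert-butyldimethylsilyl)oxy]-3-methylpentyl}-5-(hydroxymethyl)-2,5,8a-trimethyldecahydronaphthalen-2-ol; 26 (2Z)-2-methylbut-2-enoic acid (angelic acid)
Product: 27 [(1S,4aR,5S,6S,8aS)-5-{(3S)-5-[(tert-butyldimethylsilyl)oxy]-3-methylpentyl}-6-hydroxy-1,4a,6-trimethyldecahydronaphthalen-1-yl]methyl (2Z)-2-methylbut-2-enoate
Conditions: 26, 2,4,6-trichlorobenzoyl chloride, Et3N, toluene, 25 °C; then 25, toluene, 80 °C
Reagents that add atoms: none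
Why: Yamaguchi-type mixed anhydride esterification run without a nucleophilic catalyst should acylate the primary neopentyl C18–OH, leave the tertiary C8–OH alone, and avoid Z-to-E isomerisation of the angelate.

Step 18
Reactants: 27 [(1S,4aR,5S,6S,8aS)-5-{(3S)-5-[(tert-butyldimethylsilyl)oxy]-3-methylpentyl}-6-hydroxy-1,4a,6-trimethyldecahydronaphthalen-1-yl]methyl (2Z)-2-methylbut-2-enoate
Product: 28 [(1S,4aR,5S,6S,8aS)-6-hydroxy-5-[(3S)-5-hydroxy-3-methylpentyl]-1,4a,6-trimethyldecahydronaphthalen-1-yl]methyl (2Z)-2-methylbut-2-enoate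
Conditions: HF·pyridine, THF/pyridine, 0 to 25 °C
Reagents that add atoms: none
Why: buffered fluoride desilylation frees the primary C15–OH under conditions that spare the angelate and the tertiary alcohol.

Step 19
Reactants: 28 [(1S,4aR,5S,6S,8aS)-6-hydroxy-5-[(3S)-5-hydroxy-3-methylpentyl]-1,4a,6-trimethyldecahydronaphthalen-1-yl]methyl (2Z)-2-methylbut-2-enoate; 29 2,2-dimethyl-1,3-dioxane-4,6-dione (Meldrum's acid)
Product: 30 3-({(3S)-5-[(1S,2S,4aS,5S,8aR)-2-hydroxy-2,5,8a-trimethyl-5-({[(2Z)-2-methylbut-2-enoyl]oxy}methyl)decahydronaphthalen-1-yl]-3-methylpentyl}oxy)-3-oxopropanoic acid (CNP0286290.1)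
Conditions: toluene, 90 °C
Reagents that add atoms: none
Why: alcoholysis of Meldrum's acid by the unhindered primary alcohol opens the dioxanedione with loss of acetone and should give the malonic acid half ester directly, the tertiary C8–OH being too hindered to compete.

**Compound list**

1 | 2-methylcyclohex-2-en-1-one | CC1=CCCCC1=O | starting material
2 | (1R)-2-methylcyclohex-2-en-1-ol | O[C@@H]1CCCC=C1C | intermediate
3 | triethyl orthopropionate | CCC(OCC)(OCC)OCC | starting material
4 | (6R)-6-[(1-ethoxyprop-1-en-1-yl)oxy]-1-methylcyclohex-1-ene (mixed ketene acetal, not isolated) | CC=C(OCC)O[C@@H]1CCCC=C1C | intermediate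
5 | ethyl 2-[(1R)-2-methylcyclohex-2-en-1-yl]propanoate (both epimers at the α-carbon) | CCOC(=O)C(C)[C@H]1CCCC=C1C | intermediate
6 | lithium 2-[(1R)-2-methylcyclohex-2-en-1-yl]propanoate (not isolated) | [Li+].[O-]C(=O)C(C)[C@H]1CCCC=C1C | intermediate
7 | (3aR,7S,7aS)-7-iodo-3,7a-dimethylhexahydro-1-benzofuran-2(3H)-one (both C3 epimers) | O=C1O[C@]2(C)[C@@H](I)CCC[C@@H]2C1C | intermediate
8 | (3S,3aR,7S,7aS)-3-[(benzyloxy)methyl]-7-iodo-3,7a-dimethylhexahydro-1-benzofuran-2(3H)-one | O=C1O[C@]2(C)[C@@H](I)CCC[C@@H]2[C@@]1(C)COCc3ccccc3 | intermediate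
9 | (2S)-3-(benzyloxy)-2-methyl-2-[(1S)-2-methylcyclohex-2-en-1-yl]propanoic acid | C(c1ccccc1)OC[C@@](C)(C(=O)O)[C@H]2CCCC=C2C | intermediate
10 | (2R)-3-(benzyloxy)-2-[(1S,2S,3S)-3-hydroxy-2-methylcyclohexyl]-2-methylpropan-1-ol | C(c1ccccc1)OC[C@@](C)(CO)[C@H]2CCC[C@H](O)[C@H]2C | intermediate
11 | (2S)-3-(benzyloxy)-2-methyl-2-[(1S)-2-methyl-3-oxocyclohexyl]propanal (epimers at the methyl-bearing ring carbon) | C(c1ccccc1)OC[C@@](C)(C=O)[C@H]2CCCC(=O)C2C | intermediate
12 | vinyltriphenylphosphonium bromide | C=C[P+](c1ccccc1)(c1ccccc1)c1ccccc1.[Br-] | starting material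
13 | sodium (3S)-3-[(2S)-1-(benzyloxy)-2-methyl-3-oxopropan-2-yl]-2-methylcyclohex-1-en-1-olate (not isolated) | C(c1ccccc1)OC[C@@](C)(C=O)[C@H]2CCCC([O-])=C2C.[Na+] | intermediate
14 | (2S)-3-(benzyloxy)-2-methyl-2-{(1R,2R)-2-methyl-3-oxo-2-[2-(triphenyl-λ5-phosphanylidene)ethyl]cyclohexyl}propanal (not isolated) | C(c1ccccc1)OC[C@@](C)(C=O)[C@H]2CCCC(=O)[C@]2(C)CC=P(c3ccccc3)(c4ccccc4)c5ccccc5 | intermediate
15 | (4aR,5S,8aR)-5-[(benzyloxy)methyl]-5,8a-dimethyl-3,4,4a,5,8,8a-hexahydronaphthalen-1(2H)-one | c1ccc(cc1)COC[C@@]2(C)C=CC[C@]3(C)[C@@H]2CCCC3=O | intermediate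
16 | (4aR,5S,8aR)-5-[(benzyloxy)methyl]-2,5,8a-trimethyl-3,4,4a,5,8,8a-hexahydronaphthalen-1(2H)-one (both C2 epimers) | c1ccc(cc1)COC[C@@]2(C)C=CC[C@]3(C)[C@@H]2CCC(C)C3=O | intermediate
17 | (4aR,5S,8aR)-5-[(benzyloxy)methyl]-2,5,8a-trimethyl-3,4,4a,5,8,8a-hexahydronaphthalen-1-yl trifluoromethanesulfonate | c1ccc(cc1)COC[C@@]2(C)C=CC[C@]3(C)[C@@H]2CCC(C)=C3OS(=O)(=O)C(F)(F)F | intermediate
18 | (3S)-3,7-dimethyloct-6-en-1-ol ((S)-citronellol) | OCC[C@@H](C)CCC=C(C)C | starting material
19 | tert-butyl{[(3S)-3,7-dimethyloct-6-en-1-yl]oxy}dimethylsilane | CC(C)(C)[Si](C)(C)OCC[C@@H](C)CCC=C(C)C | intermediate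
20 | (4S)-6-[(tert-butyldimethylsilyl)oxy]-4-methylhexanal | CC(C)(C)[Si](C)(C)OCC[C@@H](C)CCC=O | intermediate
21 | tert-butyldimethyl{[(3R)-3-methylpent-4-en-1-yl]oxy}silane | CC(C)(C)[Si](C)(C)OCC[C@@H](C)C=C | intermediate
22 | 9-{(3S)-5-[(tert-butyldimethylsilyl)oxy]-3-methylpentyl}-9-borabicyclo[3.3.1]nonane (not isolated) | CC(C)(C)[Si](C)(C)OCC[C@@H](C)CCB1C2CCCC1CCC2 | intermediate
23 | tert-butyl({(3S)-5-[(4aS,5S,8aR)-5-[(benzyloxy)methyl]-2,5,8a-trimethyl-3,4,4a,5,8,8a-hexahydronaphthalen-1-yl]-3-methylpentyl}oxy)dimethylsilane | c1ccc(cc1)COC[C@@]2(C)C=CC[C@]3(C)[C@@H]2CCC(C)=C3CC[C@H](C)CCO[Si](C)(C)C(C)(C)C | intermediate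
24 | [(1S,4aR,8aS)-5-{(3S)-5-[(tert-butyldimethylsilyl)oxy]-3-methylpentyl}-1,4a,6-trimethyl-1,2,3,4,4a,7,8,8a-octahydronaphthalen-1-yl]methanol | OC[C@@]1(C)CCC[C@]2(C)[C@@H]1CCC(C)=C2CC[C@H](C)CCO[Si](C)(C)C(C)(C)C | intermediate
25 | (1S,2S,4aS,5S,8aR)-1-{(3S)-5-[(tert-butyldimethylsilyl)oxy]-3-methylpentyl}-5-(hydroxymethyl)-2,5,8a-trimethyldecahydronaphthalen-2-ol | OC[C@@]1(C)CCC[C@]2(C)[C@@H]1CC[C@](C)(O)[C@H]2CC[C@H](C)CCO[Si](C)(C)C(C)(C)C | intermediate
26 | (2Z)-2-methylbut-2-enoic acid (angelic acid) | C/C=C(/C)C(=O)O | starting material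
27 | [(1S,4aR,5S,6S,8aS)-5-{(3S)-5-[(tert-butyldimethylsilyl)oxy]-3-methylpentyl}-6-hydroxy-1,4a,6-trimethyldecahydronaphthalen-1-yl]methyl (2Z)-2-methylbut-2-enoate | C/C=C(/C)C(=O)OC[C@@]1(C)CCC[C@]2(C)[C@@H]1CC[C@](C)(O)[C@H]2CC[C@H](C)CCO[Si](C)(C)C(C)(C)C | intermediate
28 | [(1S,4aR,5S,6S,8aS)-6-hydroxy-5-[(3S)-5-hydroxy-3-methylpentyl]-1,4a,6-trimethyldecahydronaphthalen-1-yl]methyl (2Z)-2-methylbut-2-enoate | C/C=C(/C)C(=O)OC[C@@]1(C)CCC[C@]2(C)[C@@H]1CC[C@](C)(O)[C@H]2CC[C@H](C)CCO | intermediate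
29 | 2,2-dimethyl-1,3-dioxane-4,6-dione (Meldrum's acid) | CC1(C)OC(=O)CC(=O)O1 | starting material
30 | 3-({(3S)-5-[(1S,2S,4aS,5S,8aR)-2-hydroxy-2,5,8a-trimethyl-5-({[(2Z)-2-methylbut-2-enoyl]oxy}methyl)decahydronaphthalen-1-yl]-3-methylpentyl}oxy)-3-oxopropanoic acid | C/C=C(/C)C(=O)OC[C@@]1(C)CCC[C@]2(C)[C@@H]1CC[C@](C)(O)[C@H]2CC[C@H](C)CCOC(=O)CC(=O)O | target

**Step count.** Total: 19 steps. Longest linear sequence: 16 steps (steps 1–10 and 14–19); steps 11–13 prepare the side-chain fragment.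

**Steps most likely to fail**

1. Step 8. The equilibrating enolate may leak to the C8 regioisomer, or addition at the congested C10 may be outrun by proton transfer and aldol side reactions. The fallback sets out from 11 and comes back at 15. Thermodynamic silylation of 11 (Me3SiCl, NaI, Et3N, MeCN) should give the tetrasubstituted silyl enol ether (2S)-3-(benzyloxy)-2-methyl-2-{(1S)-2-methyl-3-[(trimethylsilyl)oxy]cyclohex-2-en-1-yl}propanal F1, which is purified. F1 and 12 are then treated with anhydrous fluoride (tetrabutylammonium difluorotriphenylsilicate, THF), which unmasks the C10 enolate regiospecifically under aprotic, non-equilibrating conditions; the same Michael–Wittig closure then leads to 15.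

2. Step 16. Boron may add at C9 instead of C8, the hindered alkene may react sluggishly, or the tertiary borane may migrate on warming. The fallback sets out from 15 and comes back at 25, building the carbinol through an exocyclic alkene:
   - Hydrogenation of 15 that spares the benzyl ether (H2, Rh/Al2O3, EtOAc) gives the saturated ketone F2.
   - KN(SiMe3)2 and PhNTf2 give the trisubstituted enol triflate F3.
   - Coupling with borane 22 (Pd(dppf)Cl2, AsPh3, Cs2CO3) gives the C8=C9 alkene F4.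
   - Hydroboration–oxidation (BH3·THF; NaOH, H2O2), reliable on this trisubstituted alkene, gives the secondary alcohol F5 with 9-H set.
   - Dess–Martin periodinane gives the C8 ketone F6.
   - Ph3P=CH2 gives the exocyclic alkene F7.
   - m-CPBA from the face away from the C10 methyl gives the spiro epoxide F8.
   - LiAlH4 opens it at the CH2 terminus to the tertiary alcohol F9.
   - H2 over Pd/C removes the benzyl group to give 25.

3. Step 14. Oxidative addition and transmetalation at the tetrasubstituted, neopentyl-flanked enol triflate may be slow, letting triflate hydrolysis or β-hydride elimination of the alkylpalladium take over. The fallback sets out from 16 and 21 and comes back at 23. Alkene 21 is converted by 9-BBN then I2/NaOMe into the iodide tert-butyl{[(3R)-5-iodo-3-methylpentyl]oxy}dimethylsilane F10. Lithium–iodine exchange (t-BuLi, Et2O, −78 °C), transmetalation with CeCl3 and addition to ketone 16 give the tertiary alcohol F11. Dehydration (SOCl2, pyridine) toward the more substituted position should give the tetrasubstituted alkene 23.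

**Further compounds**

F1 | step 8 | (2S)-3-(benzyloxy)-2-methyl-2-{(1S)-2-methyl-3-[(trimethylsilyl)oxy]cyclohex-2-en-1-yl}propanal | C(c1ccccc1)OC[C@@](C)(C=O)[C@H]2CCCC(O[Si](C)(C)C)=C2C
F2 | step 16 | (4aR,5S,8aR)-5-[(benzyloxy)methyl]-5,8a-dimethyloctahydronaphthalen-1(2H)-one | c1ccc(cc1)COC[C@@]2(C)CCC[C@]3(C)[C@@H]2CCCC3=O
F3 | step 16 | (4aR,5S,8aR)-5-[(benzyloxy)methyl]-5,8a-dimethyl-3,4,4a,5,6,7,8,8a-octahydronaphthalen-1-yl trifluoromethanesulfonate | c1ccc(cc1)COC[C@@]2(C)CCC[C@]3(C)[C@@H]2CCC=C3OS(=O)(=O)C(F)(F)F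
F4 | step 16 | tert-butyl({(3S)-5-[(4aS,5S,8aR)-5-[(benzyloxy)methyl]-5,8a-dimethyl-3,4,4a,5,6,7,8,8a-octahydronaphthalen-1-yl]-3-methylpentyl}oxy)dimethylsilane | c1ccc(cc1)COC[C@@]2(C)CCC[C@]3(C)[C@@H]2CCC=C3CC[C@H](C)CCO[Si](C)(C)C(C)(C)C
F5 | step 16 | (1S,2S,4aS,5S,8aR)-5-[(benzyloxy)methyl]-1-{(3S)-5-[(tert-butyldimethylsilyl)oxy]-3-methylpentyl}-5,8a-dimethyldecahydronaphthalen-2-ol | c1ccc(cc1)COC[C@@]2(C)CCC[C@]3(C)[C@@H]2CC[C@H](O)[C@H]3CC[C@H](C)CCO[Si](C)(C)C(C)(C)C
F6 | step 16 | (1S,4aS,5S,8aR)-5-[(benzyloxy)methyl]-1-{(3S)-5-[(tert-butyldimethylsilyl)oxy]-3-methylpentyl}-5,8a-dimethyloctahydronaphthalen-2(1H)-one | c1ccc(cc1)COC[C@@]2(C)CCC[C@]3(C)[C@@H]2CCC(=O)[C@H]3CC[C@H](C)CCO[Si](C)(C)C(C)(C)C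
F7 | step 16 | tert-butyl({(3S)-5-[(1R,4aS,5S,8aS)-5-[(benzyloxy)methyl]-5,8a-dimethyl-2-methylidenedecahydronaphthalen-1-yl]-3-methylpentyl}oxy)dimethylsilane | c1ccc(cc1)COC[C@@]2(C)CCC[C@]3(C)[C@@H]2CCC(=C)[C@H]3CC[C@H](C)CCO[Si](C)(C)C(C)(C)C
F8 | step 16 | tert-butyl({(3S)-5-[(1S,2S,4aS,5S,8aR)-5-[(benzyloxy)methyl]-5,8a-dimethyloctahydro-1H-spiro[naphthalene-2,2'-oxiran]-1-yl]-3-methylpentyl}oxy)dimethylsilane | c1ccc(cc1)COC[C@@]2(C)CCC[C@]3(C)[C@@H]2CC[C@@]4(CO4)[C@H]3CC[C@H](C)CCO[Si](C)(C)C(C)(C)C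
F9 | step 16 | (1S,2S,4aS,5S,8aR)-5-[(benzyloxy)methyl]-1-{(3S)-5-[(tert-butyldimethylsilyl)oxy]-3-methylpentyl}-2,5,8a-trimethyldecahydronaphthalen-2-ol | c1ccc(cc1)COC[C@@]2(C)CCC[C@]3(C)[C@@H]2CC[C@](C)(O)[C@H]3CC[C@H](C)CCO[Si](C)(C)C(C)(C)C
F10 | step 14 | tert-butyl{[(3R)-5-iodo-3-methylpentyl]oxy}dimethylsilane | CC(C)(C)[Si](C)(C)OCC[C@@H](C)CCI
F11 | step 14 | (4aR,5S,8aR)-5-[(benzyloxy)methyl]-1-{(3S)-5-[(tert-butyldimethylsilyl)oxy]-3-methylpentyl}-2,5,8a-trimethyl-1,2,3,4,4a,5,8,8a-octahydronaphthalen-1-ol (C1 and C2 undefined) | c1ccc(cc1)COC[C@@]2(C)C=CC[C@]3(C)[C@@H]2CCC(C)C3(O)CC[C@H](C)CCO[Si](C)(C)C(C)(C)C
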